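Everything rests on cutting the seven-membered ring at both bonds of its single CH2 carbon. That carbon is flanked by the free carbinol and the angelate-bearing carbinol. Each of these hangs on a quaternary carbon (the methyl-bearing cyclobutane carbon and the C(CH3)(CH2OAc) carbon), so both map onto formyl groups without alpha hydrogens. Nitromethane stitches them together in one flask: two C–C bonds, the cycloheptane and the 1,3-dioxygenation arise at once. The precursor is a bicyclo[3.1.1]heptane dialdehyde whose formyl-bearing carbons share one cyclobutane face. Ozonolysis of a tricyclic cyclohexene releases it, which guarantees this geometry and carries the side-chain quaternary centre, set earlier under reagent control.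

Key step: step 21

Atom labels (kept for the same carbons in every compound):
- Ca = CH–O-angelate
- Cb = ring CH2
- Cc = CH–OH
- Cd = quaternary cyclobutane carbon bearing CH3
- Ce = cyclobutane CH bonded to Cj
- Cf = cyclobutane CH bonded to Ck
- Cg = cyclobutane CH bonded to Ch
- Ch = ketone carbon
- Ci = CH2 next to it
- Cj = CH(CH3)
- Ck = C(CH3)(CH2OAc)

Orientation in 38: the Ca–O bond and the Ck methyl point to the Ce side of the seven-membered ring, and Cc–OH and Ck–CH2OAc point to the Cg side. The Cd methyl lies over the Ch–Ci–Cj bridge and the Cj methyl points toward Cf.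

Assumption: (R)-Wieland–Miescher ketone is taken as a catalogue compound in enantiopure form.

Remark on the chemistry: pseudo-equatorial positions alternate along the four-atom bridge Cc–Cb–Ca–Ck, so a 1,3-trans diol cannot carry both hydroxyls pseudo-equatorial. The nitroaldol step is therefore trusted only for Ca, and Cc is set afterwards under reagent control.

Step 1
Reactants: 1 (R)-Wieland–Miescher ketone
Product: 2 dienol ether ketone (8aR)-6-ethoxy-8a-methyl-3,7,8,8a-tetrahydronaphthalen-1(2H)-one
Conditions: HC(OEt)3, p-TsOH·H2O (cat.), EtOH, 25 °C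
Reagents that add atoms: triethyl orthoformate, CCOC(OCC)OCC
Why: Acid-catalysed dienol ether formation (the orthoformate method used for steroidal 4-en-3-ones) masks the enone, while the Cg ketone stays free because the adjacent quaternary Cd disfavours its ketal, and no stereocentre is touched.

Step 2
Reactants: 2 dienol ether ketone
Product: 3 hydroxy ketone (Ch–OH equatorial and trans to the angular methyl)
Conditions: KN(SiMe3)2, THF, −78 °C; then 2-(phenylsulfonyl)-3-phenyloxaziridine, −78 °C; AcOH quench
Reagents that add atoms: 2-(phenylsulfonyl)-3-phenyloxaziridine, O=S(=O)(c1ccccc1)N1OC1c1ccccc1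
Why: Davis enolate hydroxylation works here because Ch is the only enolisable position of 2, and the oxidant should come anti to the axial angular methyl so that the new hydroxyl sits equatorial and trans to it, a centre that is erased again in step 16.

Step 3
Reactants: 3 hydroxy ketone
Product: 4 silyloxy ketone (TBS ether of 3)
Conditions: t-BuMe2SiCl, imidazole, DMF, 25 °C
Reagents that add atoms: tert-butyldimethylsilyl chloride, CC(C)(C)[Si](C)(C)Cl
Why: Standard silylation of a secondary alcohol gives an ether that survives the bases, organolithiums and oxidants of steps 4 to 14, with no change at any stereocentre.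

Step 4
Reactants: 4 silyloxy ketone
Product: 6 hydroxy enone (Cg–OH cis and Ch–OTBS trans to the angular methyl), via dienol ether alcohol 5 (not isolated)
Conditions: NaBH4, MeOH–THF, 0 °C; then 1 M HCl, THF, 0 to 25 °C
Reagents that add atoms: water, O
Why: Borohydride reduction takes place by axial attack on the face opposite the angular methyl, as known for the parent diketone, which sets Cg–OH equatorial and cis to that methyl, and the acidic work-up hydrolyses the enol ether back to the conjugated enone.

Step 5
Reactants: 6 hydroxy enone
Product: 7 enone mesylate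
Conditions: MsCl, Et3N, CH2Cl2, 0 °C
Reagents that add atoms: methanesulfonyl chloride, CS(=O)(=O)Cl
Why: Mesylation through sulfene tolerates the crowding around the neopentyl-type Cg–OH and keeps its configuration since the C–O bond is not broken.

Step 6
Reactants: 7 enone mesylate
Product: 8 cis-decalone mesylate (Ce–H cis to the Cd methyl)
Conditions: H2 (1 atm), Pd/C, pyridine, 25 °C
Reagents that add atoms: none
Why: Catalytic hydrogenation of angularly methylated octalones in a basic medium adds hydrogen so as to give the cis-fused decalone, which places Ce–H cis to the Cd methyl as the later cyclobutane requires.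

Step 7
Reactants: 8 cis-decalone mesylate
Product: 9 tricyclic ketone 3-(tert-butyldimethylsilyloxy)-1-methyltricyclo[4.4.0.0(2,7)]decan-8-one
Conditions: KOt-Bu, t-BuOH–THF, 25 to 50 °C
Reagents that add atoms: none
Why: In this intramolecular enolate alkylation under equilibrating conditions only the Cf enolate of the conformer with Cf axial can reach the rear of the equatorial Cg–OMs bond, so SN2 closure with inversion at Cg forms the cyclobutane and fixes Cf and Cg, which is the classical keto-sulfonate entry to tricyclo[4.4.0.0(2,7)]decanes.

Step 8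
Reactants: 9 tricyclic ketone
Product: 10 tricyclic enone (Ck=O conjugated with Ca=Cc)
Conditions: LiN(i-Pr)2, THF, −78 °C; then PhS(Cl)=Nt-Bu, −78 °C
Reagents that add atoms: none
Why: Mukaiyama one-pot dehydrogenation of the lithium enolate is regiochemically unambiguous because Cf is now a bridgehead and 9 can enolise only toward Ca, just as nopinone does.

Step 9
Reactants: 10 tricyclic enone
Product: 11 tertiary allylic alcohol (both epimers at Ck)
Conditions: MeLi, Et2O, −78 °C; H2O quench
Reagents that add atoms: methyllithium, [Li]C
Why: 1,2-Addition of methyllithium to a non-enolisable enone is clean, and the mixture of carbinol epimers at Ck is irrelevant because this centre becomes trigonal in step 10.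

Step 10
Reactants: 11 tertiary allylic alcohol
Product: 12 transposed enone (Cc=O conjugated with Ca=Ck–CH3)
Conditions: pyridinium chlorochromate C5H5NH[CrO3Cl], 4 Å sieves, CH2Cl2, 25 °C
Reagents that add atoms: pyridinium chlorochromate, [O-][Cr](=O)(=O)Cl.c1cc[nH+]cc1
Why: In the Dauben–Michno oxidative transposition the tertiary allylic chromate ester shifts suprafacially to Cc and is oxidised there, a sequence well tried for the alkylative 1,3-carbonyl transposition of cyclic enones including pinane-type ones.

Step 11
Reactants: 12 transposed enone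
Product: 13 allylic alcohol ((R)-carbinol at Cc with the hydroxyl on the Cg side)
Conditions: (S)-2-methyl-CBS-oxazaborolidine (0.2 equiv), catecholborane, toluene, −78 °C
Reagents that add atoms: none
Why: Corey–Bakshi–Shibata reduction is needed because the two faces of the Cc carbonyl see nearly mirror-image surroundings, so the catalyst, reading quaternary Cd as the large and the alkenyl CH as the small group, should deliver hydride from the Ce side and set the (R)-carbinol with its hydroxyl on the Cg side.

Step 12
Reactants: 13 allylic alcohol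
Product: 14 tributylstannylmethyl ether
Conditions: KH, 18-crown-6 (cat.), Bu3SnCH2I, THF, 0 to 25 °C
Reagents that add atoms: (iodomethyl)tributylstannane, CCCC[Sn](CI)(CCCC)CCCC
Why: Williamson etherification of the potassium alkoxide with the reactive primary iodide leaves the carbinol configuration untouched.

Step 13
Reactants: 14 tributylstannylmethyl ether
Product: 16 homoallylic alcohol (Ck quaternary with CH2OH on the Cg side and CH3 on the Ce side; Ca=Cc), via lithiomethyl ether 15 (not isolated)
Conditions: n-BuLi, THF, −78 °C; H2O quench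
Reagents that add atoms: none
Why: Tin–lithium exchange triggers the Wittig–Still [2,3]-sigmatropic rearrangement, which in a ring must be suprafacial, so the CH2OH group arrives at Ck on the Cg side where the Cc–O bond was, creating the quaternary centre and the Ca=Cc double bond in one event.

Step 14
Reactants: 16 homoallylic alcohol
Product: 17 PMB ether
Conditions: NaH, 4-MeOC6H4CH2Cl, Bu4NI (cat.), DMF, 0 to 25 °C
Reagents that add atoms: 4-methoxybenzyl chloride, COc1ccc(CCl)cc1
Why: Williamson benzylation of the primary alkoxide installs a group that can chelate in step 21 and can be turned into a cyclic acetal in step 22, with no stereocentre involved.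

Step 15
Reactants: 17 PMB ether
Product: 18 Ch alcohol
Conditions: Bu4NF, THF, 50 °C
Reagents that add atoms: none
Why: Fluoride-induced desilylation frees Ch–OH selectively because the only other protecting group is a benzyl-type ether.

Step 16
Reactants: 18 Ch alcohol
Product: 19 tricyclic ketone (Ch=O)
Conditions: Dess–Martin periodinane, CH2Cl2, 25 °C
Reagents that add atoms: none
Why: Dess–Martin oxidation converts the single free alcohol into the nopinone-type ketone under neutral conditions that spare the alkene and the PMB ether.

Step 17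
Reactants: 19 tricyclic ketone
Product: 20 dienone (Ch=O conjugated with Ci=Cj)
Conditions: LiN(i-Pr)2, THF, −78 °C; then PhS(Cl)=Nt-Bu, −78 °C
Reagents that add atoms: none
Why: A second Mukaiyama dehydrogenation can only run toward Ci because Cg is a bridgehead, which gives the apoverbenone-type enone.

Step 18
Reactants: 20 dienone
Product: 21 methylated ketone (Cj–CH3 pointing toward Cf)
Conditions: Me2CuLi (from CuI and MeLi), Et2O, −78 to −20 °C; aq. NH4Cl
Reagents that add atoms: lithium dimethylcuprate, [Li+].C[Cu-]C
Why: Conjugate addition of the Gilman cuprate to this apoverbenone-type enone occurs anti to the bridge that carries the inward-pointing Cd methyl, so the new Cj methyl ends on the Cf side as in 38.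

Step 19
Reactants: 21 methylated ketone
Product: 22 ketal alkene
Conditions: Me3SiOCH2CH2OSiMe3, Me3SiOTf (cat.), CH2Cl2, −78 to −20 °C
Reagents that add atoms: 1,2-bis(trimethylsilyloxy)ethane, C[Si](C)(C)OCCO[Si](C)(C)C
Why: Noyori ketalisation protects the hindered ketone at low temperature without the protic acid that could open the strained ring system, and it is needed because Cc is later set by a borane reduction.

Step 20
Reactants: 22 ketal alkene
Product: 24 bicyclo[3.1.1]heptane dialdehyde (formyl on Cd and on Ck), via secondary ozonide 23 (not isolated)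
Conditions: O3, CH2Cl2, −78 °C (Sudan red end point); then Me2S, −78 to 25 °C
Reagents that add atoms: ozone, [O-][O+]=O
Why: Ozonolysis with reductive work-up cleaves the only C=C bond, stopping at the indicator end point spares the anisyl ring, and because Ca and Cc were ring neighbours the two formyl groups emerge on the same cyclobutane face with Cd, Cf and Ck unchanged.

Step 21
Reactants: 24 bicyclo[3.1.1]heptane dialdehyde; 25 nitromethane
Product: 27 tricyclic 2-nitro-1,3-diol (Ca–OH on the Ce side; Cb and Cc left open), via mono-nitroaldol adduct 26 (not isolated)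
Conditions: CH3NO2 (1.05 equiv), 1,1,3,3-tetramethylguanidine (0.2 equiv), THF, 0 to 25 °C
Reagents that add atoms: none
Why: Tetramethylguanidine forms the nitronate of 25, which adds to one formyl group (drawn for the Ck-bound one, 26), and the more acidic secondary nitronate of 26 then attacks the remaining formyl group, so that Cb receives both of its ring bonds. This is the double Henry (nitroaldol) cyclisation of a dialdehyde, the reaction type that converts periodate-cleaved sugars into nitro sugars and nitrocyclitols, and every C–C bond formed is reversible under the conditions. The cycloheptane closes in a 7-(enolexo)-exo-trig mode, which the cyclobutane favours by holding Cc and Ck on one face at the span of a four-atom bridge. Ca is controlled by Ck: Felkin–Anh attack anti to the cage carbon Cf and past the small methyl group (a cation bridging the aldehyde and ether oxygens selects the same face) puts the hydroxyl on the Ce side, and this epimer is also the one that keeps CH2OPMB pseudo-equatorial in the twisted bridge. Cb takes the nitro group on the open outer side with Ca–H eclipsing the nitronate to avoid allylic strain, and Cc should place its hydroxyl pseudo-equatorial, trans to the nitro group and cis to Ca–OH, but neither centre is relied on because both are erased in steps 23 and 24. The step needs ring closure to win over uptake of a second nitromethane and needs face selectivity at Ca; the first is secured by one equivalent of 25, reversibility, the absence of alpha hydrogens and the proximity of the formyl groups, the second only by the methyl versus CH2OPMB contrast at Ck, which is where the risk of the route sits.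

Step 22
Reactants: 27 tricyclic 2-nitro-1,3-diol
Product: 28 anisylidene acetal nitro alcohol (dioxane across Ca–O and the primary oxygen; Cc–OH free)
Conditions: DDQ, 4 Å sieves, CH2Cl2, 0 °C
Reagents that add atoms: none
Why: Anhydrous DDQ oxidation turns the PMB ether into an oxocarbenium ion that only the 1,3-related Ca–OH can capture in a six-membered ring, which masks Ca–O together with the primary oxygen, leaves Cc–OH free and puts the anisyl group equatorial on the new dioxane.

Step 23
Reactants: 28 anisylidene acetal nitro alcohol
Product: 29 alpha-nitro ketone (Cc=O)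
Conditions: Dess–Martin periodinane, CH2Cl2, 25 °C
Reagents that add atoms: none
Why: Dess–Martin oxidation of the lone free carbinol gives the alpha-nitro ketone, a known outcome for beta-nitro alcohols, and merges both possible Cc epimers into one compound.

Step 24
Reactants: 29 alpha-nitro ketone
Product: 30 acetal ketone (Cb now CH2)
Conditions: Bu3SnH, AIBN (cat.), toluene, 80 °C
Reagents that add atoms: none
Why: Radical denitration with tributyltin hydride is especially easy for alpha-nitro ketones because the intermediate radical is carbonyl-stabilised, and it removes the Cb stereocentre.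

Step 25
Reactants: 30 acetal ketone
Product: 31 acetal alcohol ((R)-carbinol at Cc with the hydroxyl on the Cg side and trans to Ca–O)
Conditions: (S)-2-methyl-CBS-oxazaborolidine (0.5 equiv), BH3·SMe2, THF, −20 °C
Reagents that add atoms: none
Why: A second Corey–Bakshi–Shibata reduction sets Cc under reagent control, the contrast between quaternary Cd and the Cb methylene being as large as in pinacolone, so hydride should enter from the Ce side and give the (R)-carbinol with its hydroxyl on the Cg side, trans to Ca–O.

Step 26
Reactants: 31 acetal alcohol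
Product: 32 triethylsilyl ether
Conditions: Et3SiOTf, 2,6-lutidine, CH2Cl2, −78 to 0 °C
Reagents that add atoms: triethylsilyl trifluoromethanesulfonate, CC[Si](CC)(CC)OS(=O)(=O)C(F)(F)F
Why: The silyl triflate is reactive enough for the hindered Cc–OH, and the triethylsilyl group is chosen so that it falls together with the ketal in step 30.

Step 27
Reactants: 32 triethylsilyl ether
Product: 33 diol (primary OH and Ca–OH free)
Conditions: H2 (1 atm), Pd(OH)2/C, EtOAc, 25 °C
Reagents that add atoms: none
Why: Hydrogenolysis of the benzylidene-type acetal is neutral, so the dioxolane and the silyl ether stay, and no alkene is present at this stage.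

Step 28
Reactants: 33 diol
Product: 34 primary acetate
Conditions: AcCl, 2,4,6-collidine, CH2Cl2, −78 °C
Reagents that add atoms: acetyl chloride, CC(=O)Cl
Why: Low-temperature acetylation with a hindered base differentiates the primary hydroxyl from the secondary neopentyl Ca–OH on steric grounds.

Step 29
Reactants: 34 primary acetate; 35 angelic acid
Product: 37 fully protected diester, via mixed anhydride 36 (not isolated)
Conditions: 2,4,6-Cl3C6H2COCl, Et3N, toluene, 25 °C; then 34, 80 °C
Reagents that add atoms: none
Why: Yamaguchi-type mixed-anhydride acylation run without a nucleophilic catalyst is the established way to esterify hindered secondary alcohols with angelic acid without Z to E isomerisation, and the C–O bond at Ca is not touched.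

Step 30
Reactants: 37 fully protected diester
Product: 38 target CNP0212099.1
Conditions: 1 M HCl, THF, 25 °C
Reagents that add atoms: water, O
Why: Mild aqueous acid hydrolyses the dioxolane and the triethylsilyl ether in one operation while both esters, the Z-alkene and all stereocentres persist.

Compound list
1 | (R)-Wieland–Miescher ketone, (8aR)-8a-methyl-3,4,8,8a-tetrahydronaphthalene-1,6(2H,7H)-dione | C[C@@]12CCC(=O)C=C1CCCC2=O | starting material
2 | dienol ether ketone, (8aR)-6-ethoxy-8a-methyl-3,7,8,8a-tetrahydronaphthalen-1(2H)-one | C[C@@]12CCC(OCC)=CC1=CCCC2=O | intermediate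
3 | hydroxy ketone, Ch–OH equatorial and trans to the angular methyl | C[C@@]12CCC(OCC)=CC1=CC[C@H](O)C2=O | intermediate
4 | silyloxy ketone, TBS ether of 3 | C[C@@]12CCC(OCC)=CC1=CC[C@H](O[Si](C)(C)C(C)(C)C)C2=O | intermediate
5 | dienol ether alcohol, Cg–OH cis to the angular methyl | C[C@@]12CCC(OCC)=CC1=CC[C@H](O[Si](C)(C)C(C)(C)C)[C@H]2O | intermediate
6 | hydroxy enone, Cg–OH cis and Ch–OTBS trans to the angular methyl | C[C@@]12CCC(=O)C=C1CC[C@H](O[Si](C)(C)C(C)(C)C)[C@H]2O | intermediate
7 | enone mesylate | C[C@@]12CCC(=O)C=C1CC[C@H](O[Si](C)(C)C(C)(C)C)[C@H]2OS(C)(=O)=O | intermediate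
8 | cis-decalone mesylate, Ce–H cis to the Cd methyl | C[C@@]12CCC(=O)C[C@@H]1CC[C@H](O[Si](C)(C)C(C)(C)C)[C@H]2OS(C)(=O)=O | intermediate
9 | tricyclic ketone, 3-(TBSO)-1-methyltricyclo[4.4.0.0(2,7)]decan-8-one | O=C1CC[C@]2(C)[C@@H]3[C@H]1[C@H]2[C@@H](O[Si](C)(C)C(C)(C)C)CC3 | intermediate
10 | tricyclic enone, 3-(TBSO)-1-methyltricyclo[4.4.0.0(2,7)]dec-9-en-8-one | O=C1C=C[C@]2(C)[C@@H]3[C@H]1[C@H]2[C@@H](O[Si](C)(C)C(C)(C)C)CC3 | intermediate
11 | tertiary allylic alcohol, Ck epimers (centre erased in step 10) | CC1(O)C=C[C@]2(C)[C@@H]3[C@H]1[C@H]2[C@@H](O[Si](C)(C)C(C)(C)C)CC3 | intermediate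
12 | transposed enone, 3-(TBSO)-1,8-dimethyltricyclo[4.4.0.0(2,7)]dec-8-en-10-one | CC1=CC(=O)[C@]2(C)[C@@H]3[C@H]1[C@H]2[C@@H](O[Si](C)(C)C(C)(C)C)CC3 | intermediate
13 | allylic alcohol, Cc–OH on the Cg side | CC1=C[C@@H](O)[C@]2(C)[C@@H]3[C@H]1[C@H]2[C@@H](O[Si](C)(C)C(C)(C)C)CC3 | intermediate
14 | tributylstannylmethyl ether of 13 | CC1=C[C@@H](OC[Sn](CCCC)(CCCC)CCCC)[C@]2(C)[C@@H]3[C@H]1[C@H]2[C@@H](O[Si](C)(C)C(C)(C)C)CC3 | intermediate
15 | lithiomethyl ether | CC1=C[C@@H](OC[Li])[C@]2(C)[C@@H]3[C@H]1[C@H]2[C@@H](O[Si](C)(C)C(C)(C)C)CC3 | intermediate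
16 | homoallylic alcohol, Ck–CH2OH on the Cg side, Ck–CH3 on the Ce side | C1=C[C@]2(C)[C@@H]3[C@@H]([C@H]2[C@@H](O[Si](C)(C)C(C)(C)C)CC3)[C@@]1(C)CO | intermediate
17 | PMB ether of 16 | C1=C[C@]2(C)[C@@H]3[C@@H]([C@H]2[C@@H](O[Si](C)(C)C(C)(C)C)CC3)[C@@]1(C)COCc4ccc(OC)cc4 | intermediate
18 | Ch alcohol | C1=C[C@]2(C)[C@@H]3[C@@H]([C@H]2[C@@H](O)CC3)[C@@]1(C)COCc4ccc(OC)cc4 | intermediate
19 | tricyclic ketone, Ch=O | C1=C[C@]2(C)[C@@H]3[C@@H]([C@H]2C(=O)CC3)[C@@]1(C)COCc4ccc(OC)cc4 | intermediate
20 | dienone, Ch=O with Ci=Cj | C1=C[C@]2(C)[C@@H]3[C@@H]([C@H]2C(=O)C=C3)[C@@]1(C)COCc4ccc(OC)cc4 | intermediate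
21 | methylated ketone, Cj–CH3 toward Cf | C1=C[C@]2(C)[C@@H]3[C@@H]([C@H]2C(=O)C[C@H]3C)[C@@]1(C)COCc4ccc(OC)cc4 | intermediate
22 | ketal alkene | C1=C[C@]2(C)[C@@H]3[C@@H]([C@H]2C5(OCCO5)C[C@H]3C)[C@@]1(C)COCc4ccc(OC)cc4 | intermediate
23 | secondary ozonide, trioxolane across Ca and Cc (these two centres transient) | C17OC(OO7)[C@]2(C)[C@@H]3[C@@H]([C@H]2C5(OCCO5)C[C@H]3C)[C@@]1(C)COCc4ccc(OC)cc4 | intermediate
24 | bicyclo[3.1.1]heptane dialdehyde, formyl on Cd and on Ck, Ch as ethylene ketal, primary oxygen as PMB ether | O=C[C@]1(C)[C@@H]2[C@@H]([C@H]1C3(OCCO3)C[C@H]2C)[C@@](C)(COCc4ccc(OC)cc4)C=O | intermediate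
25 | nitromethane | C[N+](=O)[O-] | starting material
26 | mono-nitroaldol adduct at the Ck-bound aldehyde | O=C[C@]1(C)[C@@H]2[C@@H]([C@H]1C3(OCCO3)C[C@H]2C)[C@@](C)(COCc4ccc(OC)cc4)[C@H](O)C[N+](=O)[O-] | intermediate
27 | tricyclic 2-nitro-1,3-diol, Ca–OH on the Ce side, Cb and Cc open (erased in steps 23 and 24) | O[C@@H]1C([N+](=O)[O-])C(O)[C@]2(C)[C@@H]3[C@@H]([C@H]2C4(OCCO4)C[C@H]3C)[C@@]1(C)COCc5ccc(OC)cc5 | intermediate
28 | anisylidene acetal nitro alcohol, aryl equatorial | COc5ccc(cc5)[C@@H]6O[C@@H]1C([N+](=O)[O-])C(O)[C@]2(C)[C@@H]3[C@@H]([C@H]2C4(OCCO4)C[C@H]3C)[C@@]1(C)CO6 | intermediate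
29 | alpha-nitro ketone | COc5ccc(cc5)[C@@H]6O[C@@H]1C([N+](=O)[O-])C(=O)[C@]2(C)[C@@H]3[C@@H]([C@H]2C4(OCCO4)C[C@H]3C)[C@@]1(C)CO6 | intermediate
30 | acetal ketone | COc5ccc(cc5)[C@@H]6O[C@@H]1CC(=O)[C@]2(C)[C@@H]3[C@@H]([C@H]2C4(OCCO4)C[C@H]3C)[C@@]1(C)CO6 | intermediate
31 | acetal alcohol, Cc–OH on the Cg side | COc5ccc(cc5)[C@@H]6O[C@@H]1C[C@@H](O)[C@]2(C)[C@@H]3[C@@H]([C@H]2C4(OCCO4)C[C@H]3C)[C@@]1(C)CO6 | intermediate
32 | triethylsilyl ether of 31 | COc5ccc(cc5)[C@@H]6O[C@@H]1C[C@@H](O[Si](CC)(CC)CC)[C@]2(C)[C@@H]3[C@@H]([C@H]2C4(OCCO4)C[C@H]3C)[C@@]1(C)CO6 | intermediate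
33 | diol | O[C@@H]1C[C@@H](O[Si](CC)(CC)CC)[C@]2(C)[C@@H]3[C@@H]([C@H]2C4(OCCO4)C[C@H]3C)[C@@]1(C)CO | intermediate
34 | primary acetate | O[C@@H]1C[C@@H](O[Si](CC)(CC)CC)[C@]2(C)[C@@H]3[C@@H]([C@H]2C4(OCCO4)C[C@H]3C)[C@@]1(C)COC(C)=O | intermediate
35 | angelic acid, (Z)-2-methylbut-2-enoic acid | C/C=C(/C)C(=O)O | starting material
36 | angelic 2,4,6-trichlorobenzoic mixed anhydride | C/C=C(/C)C(=O)OC(=O)c1c(Cl)cc(Cl)cc1Cl | intermediate
37 | fully protected diester | C/C=C(/C)C(=O)O[C@@H]1C[C@@H](O[Si](CC)(CC)CC)[C@]2(C)[C@@H]3[C@@H]([C@H]2C4(OCCO4)C[C@H]3C)[C@@]1(C)COC(C)=O | intermediate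
38 | CNP0212099.1, 3-(acetoxymethyl)-4-angeloyloxy-6-hydroxy-3,7,11-trimethyltricyclo[5.4.0.0(2,8)]undecan-9-one | C/C=C(/C)C(=O)O[C@@H]1C[C@@H](O)[C@]2(C)[C@@H]3[C@@H]([C@H]2C(=O)C[C@H]3C)[C@@]1(C)COC(C)=O | target

Total step count: 30. Longest linear sequence: 30 steps (from 1).

Steps most likely to fail

**Step 21.**
- What may go wrong: the twist sense of the forming four-atom bridge may be steered too weakly by Ck. Facial selectivity at Ca would then erode and the diastereomers would equilibrate through retro-nitroaldol reaction.
- Fallback: a stereochemical reset that sets out from 27, taken as the whole diastereomer mixture.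
- Radical denitration (Bu3SnH, AIBN, toluene, 110 °C) should give the denitrated diol F1. Dess–Martin oxidation of both carbinols gives the 1,3-diketone F2, in which Ca and Cc are trigonal. DDQ in wet CH2Cl2 removes the PMB group to give the hydroxy diketone F3.
- Me4NBH(OAc)3 in MeCN–AcOH at −20 °C then reduces twice by intramolecular hydride delivery (Evans–Saksena reduction). The primary hydroxyl on the Cg side hands hydride to Ca from that side, which sends the hydroxyl to the Ce side. The new Ca–OH then hands hydride to Cc from the Ce side, which sends that hydroxyl to the Cg side and gives the triol F4.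
- 4-MeOC6H4CH(OMe)2 with pyridinium p-toluenesulfonate closes the six-membered acetal on the primary and Ca oxygens. This is 31, where the route is rejoined.

**Step 7.**
- What may go wrong: displacement at Cg, which is flanked by quaternary Cd and by the bulky silyloxy group, may be too slow. Elimination or O-alkylation of the enolate could then take over.
- Fallback: replace the sulfonate by a far more reactive and less crowded cyclic sulfate, setting out from 6.
- Bu4NF gives the diol enone F5, and hydrogenation (H2, Pd/C, pyridine) gives the cis-fused diol ketone F6. SOCl2 and Et3N followed by NaIO4 with RuCl3 (cat.) give the cyclic sulfate F7.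
- KOt-Bu closes the cyclobutane by attack of Cf on Cg, the only sulfate carbon whose rear side it can reach. Aqueous H2SO4 in THF hydrolyses the resulting sulfate monoester to the tricyclic hydroxy ketone F8.
- t-BuMe2SiCl with imidazole then returns to 9.

**Step 11.**
- What may go wrong: poor facial discrimination by the oxazaborolidine, because quaternary Cd and the alkenyl arm may compete for the role of the large group.
- Fallback: give up asymmetric induction and rely on separation with recycling, setting out from 12.
- Luche reduction (NaBH4, CeCl3·7H2O, MeOH) should give 13 together with the epimeric allylic alcohol F9. The two diastereomers are separated by chromatography, F9 is oxidised back to 12 with MnO2 and reduced again, and the route continues from 13.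

Further compounds
F1 | step 21 | denitrated diol | OC1CC(O)[C@]2(C)[C@@H]3[C@@H]([C@H]2C4(OCCO4)C[C@H]3C)[C@@]1(C)COCc5ccc(OC)cc5
F2 | step 21 | 1,3-diketone | O=C1CC(=O)[C@]2(C)[C@@H]3[C@@H]([C@H]2C4(OCCO4)C[C@H]3C)[C@@]1(C)COCc5ccc(OC)cc5
F3 | step 21 | hydroxy diketone | O=C1CC(=O)[C@]2(C)[C@@H]3[C@@H]([C@H]2C4(OCCO4)C[C@H]3C)[C@@]1(C)CO
F4 | step 21 | triol | O[C@@H]1C[C@@H](O)[C@]2(C)[C@@H]3[C@@H]([C@H]2C4(OCCO4)C[C@H]3C)[C@@]1(C)CO
F5 | step 7 | diol enone | C[C@@]12CCC(=O)C=C1CC[C@H](O)[C@H]2O
F6 | step 7 | cis-fused diol ketone | C[C@@]12CCC(=O)C[C@@H]1CC[C@H](O)[C@H]2O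
F7 | step 7 | cyclic sulfate | C[C@@]12CCC(=O)C[C@@H]1CC[C@@H]3OS(=O)(=O)O[C@@H]23
F8 | step 7 | tricyclic hydroxy ketone | O=C1CC[C@]2(C)[C@@H]3[C@H]1[C@H]2[C@@H](O)CC3
F9 | step 11 | epimeric allylic alcohol | CC1=C[C@H](O)[C@]2(C)[C@@H]3[C@H]1[C@H]2[C@@H](O[Si](C)(C)C(C)(C)C)CC3
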